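**Plan**
1. Numbering used throughout (daucane): C1 = quaternary ring-fusion carbon (CH3), C2 = CH–O(angelate), C3 = CH2, C4 = C(OH)(iPr), C5 = ring-fusion CH, C6 = CH–O(anisate), C7 = CH2, C8 = C(CH3)=, C9 = CH=, C10 = CH2; β is the face of the C1 methyl.
2. Retrosynthesis: the ester C–O bonds at C2 and C6 are cut first; then C7–C8 and C5–C1 are cut together, which opens both rings to one acyclic chain; the chain is cut at C6–C7 (MeMgBr), C4–iPr (organocopper), C5–C6 (chloroformate), C2–C3 (propargylation) and C1=C10 (Wittig).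
3. Enabling feature: in the seven-membered ring the run C5–C6–C7 has its oxygen on the middle carbon and is flanked by the oxygenated C4 of the five-membered ring. This is the pattern of a 2-silyloxyallyl cation released from a C4–C5 epoxide beside an enol silyl ether. C8–C9–C10–C1 is then a 1,3-diene, held to C5 by the three-atom tether C2–C3–C4.
4. Forward: a linear chain is grown from crotonaldehyde; one epoxide-triggered intramolecular (4+3) cycloaddition closes the five- and the seven-membered ring together. The cycloaddition must leave the alkene at C9=C10, so a helper double bond C7=C8 (Saegusa–Ito) is added and taken out again by 1,4-hydrogenation, which leaves C8=C9.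
5. Stereochemistry: C2 from a catalytic asymmetric propargylation; C4 and C5 from a Sharpless epoxide (retention at C4, inversion at C5 in the key step); C1 from the tether-controlled, trans-fusing transition state; C6 from hydride delivery by the C4 hydroxyl; the (Z)-ester from angelic acid itself.

Key step: step 12

Remarks: TBS = tert-butyldimethylsilyl, TES = triethylsilyl. "Dauc-" names mean the 1,8-dimethyl-4-isopropyl-perhydroazulene skeleton numbered as in line 1.
Assumption: (R)-TRIP is taken to deliver the propargyl group to the aldehyde face that gives the (4R)-alcohol, by analogy with aryl and alkenyl aldehydes; if the sense proves opposite, the (S)-acid is used and nothing else changes.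

**Route**

Step 1
Reactants: 1 (E)-but-2-enal (crotonaldehyde); 2 2-(triphenylphosphoranylidene)propanal
Product: 3 (2E,4E)-2-methylhexa-2,4-dienal
Conditions: toluene, 90 °C
Reagents that add atoms: none
Why: Wittig olefination with a formyl-stabilised ylide should run under thermodynamic control and give the (E)-trisubstituted enal (formyl trans to the chain), the crotyl double bond staying (E).

Step 2
Reactants: 3 (2E,4E)-2-methylhexa-2,4-dienal; 4 allenylboronic acid pinacol ester
Product: 5 (4R,5E,7E)-5-methylnona-5,7-dien-1-yn-4-ol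
Conditions: (R)-TRIP [(R)-3,3'-bis(2,4,6-triisopropylphenyl)-1,1'-binaphthyl-2,2'-diyl hydrogen phosphate] (5 mol%), 4 Å MS, toluene, −20 °C; aqueous work-up
Reagents that add atoms: none
Why: Chiral-phosphoric-acid-catalysed propargylboration: the allenylboronate should add 1,2 to the aldehyde through a closed six-membered SE2′ transition state, the catalyst choosing the aldehyde face and so setting C2.

Step 3
Reactants: 5 (4R,5E,7E)-5-methylnona-5,7-dien-1-yn-4-ol
Product: 6 tert-butyldimethyl{[(4R,5E,7E)-5-methylnona-5,7-dien-1-yn-4-yl]oxy}silane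
Conditions: TBSCl, imidazole, DMF, rt
Reagents that add atoms: tert-butyldimethylsilyl chloride, CC(C)(C)[Si](C)(C)Cl
Why: Standard silyl ether formation on a secondary alcohol; the group has to survive base, hydride and Lewis acid and to be less labile than a triethylsilyl ether.

Step 4
Reactants: 6 tert-butyldimethyl{[(4R,5E,7E)-5-methylnona-5,7-dien-1-yn-4-yl]oxy}silane
Product: 8 methyl (5R,6E,8E)-5-[(tert-butyldimethylsilyl)oxy]-6-methyldeca-6,8-dien-2-ynoate, via lithium acetylide 7 (not isolated)
Conditions: n-BuLi, THF, −78 °C; then ClCO2Me, −78 → 0 °C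
Reagents that add atoms: methyl chloroformate, COC(=O)Cl
Why: Deprotonation of the terminal alkyne and C-acylation of the acetylide with a chloroformate is a standard route to 2-ynoates; no stereocenter is touched.

Step 5
Reactants: 8 methyl (5R,6E,8E)-5-[(tert-butyldimethylsilyl)oxy]-6-methyldeca-6,8-dien-2-ynoate
Product: 9 methyl (2E,5R,6E,8E)-5-[(tert-butyldimethylsilyl)oxy]-6-methyl-3-(propan-2-yl)deca-2,6,8-trienoate
Conditions: iPrMgCl, CuBr·SMe2, THF, −78 °C; MeOH quench at −78 °C
Reagents that add atoms: isopropylmagnesium chloride, CC(C)[Mg]Cl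
Why: Conjugate carbocupration of a 2-ynoate is a syn addition at −78 °C; protonation of the vinylcopper with retention should place isopropyl cis to H and the C3 chain cis to the ester, the geometry that later fixes C4 relative to C5.

Step 6
Reactants: 9 methyl (2E,5R,6E,8E)-5-[(tert-butyldimethylsilyl)oxy]-6-methyl-3-(propan-2-yl)deca-2,6,8-trienoate
Product: 10 (2E,5R,6E,8E)-5-[(tert-butyldimethylsilyl)oxy]-6-methyl-3-(propan-2-yl)deca-2,6,8-trien-1-ol
Conditions: iBu2AlH, CH2Cl2, −78 °C
Reagents that add atoms: none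
Why: 1,2-Reduction of the enoate by iBu2AlH at low temperature should give the allylic alcohol without touching the diene or the silyl ether.

Step 7
Reactants: 10 (2E,5R,6E,8E)-5-[(tert-butyldimethylsilyl)oxy]-6-methyl-3-(propan-2-yl)deca-2,6,8-trien-1-ol
Product: 11 {(2R,3R)-3-[(2R,3E,5E)-2-(TBS-oxy)-3-methylhepta-3,5-dien-1-yl]-3-(propan-2-yl)oxiran-2-yl}methanol
Conditions: Ti(OiPr)4 (10 mol%), D-(−)-diisopropyl tartrate (12 mol%), tBuOOH, 4 Å MS, CH2Cl2, −20 °C
Reagents that add atoms: tert-butyl hydroperoxide, CC(C)(C)OO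
Why: Sharpless asymmetric epoxidation: the titanium–tartrate catalyst epoxidises only the allylic alcohol (the diene is not a substrate) and the D-(−)-tartrate should give the (2R,3R)-epoxide under reagent control, which sets C4 and, before its later inversion, C5.

Step 8
Reactants: 11 {(2R,3R)-3-[(2R,3E,5E)-2-(TBS-oxy)-3-methylhepta-3,5-dien-1-yl]-3-(propan-2-yl)oxiran-2-yl}methanol
Product: 12 (2S,3R)-3-[(2R,3E,5E)-2-(TBS-oxy)-3-methylhepta-3,5-dien-1-yl]-3-(propan-2-yl)oxirane-2-carbaldehyde
Conditions: Dess–Martin periodinane, NaHCO3, CH2Cl2, 0 °C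
Reagents that add atoms: none
Why: Dess–Martin oxidation under buffered, non-acidic conditions should give the epoxy aldehyde without opening the trisubstituted epoxide.

Step 9
Reactants: 12 (2S,3R)-3-[(2R,3E,5E)-2-(TBS-oxy)-3-methylhepta-3,5-dien-1-yl]-3-(propan-2-yl)oxirane-2-carbaldehyde
Product: 13 1-{(2R,3R)-3-[(2R,3E,5E)-2-(TBS-oxy)-3-methylhepta-3,5-dien-1-yl]-3-(propan-2-yl)oxiran-2-yl}ethan-1-ol (both carbinol epimers)
Conditions: MeMgBr, THF, −78 °C
Reagents that add atoms: methylmagnesium bromide, C[Mg]Br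
Why: Grignard 1,2-addition to the aldehyde adds C7; the new carbinol centre forms as a mixture and is removed in step 10.

Step 10
Reactants: 13 1-{(2R,3R)-3-[(2R,3E,5E)-2-(TBS-oxy)-3-methylhepta-3,5-dien-1-yl]-3-(propan-2-yl)oxiran-2-yl}ethan-1-ol
Product: 14 1-{(2S,3R)-3-[(2R,3E,5E)-2-(TBS-oxy)-3-methylhepta-3,5-dien-1-yl]-3-(propan-2-yl)oxiran-2-yl}ethan-1-one
Conditions: Dess–Martin periodinane, NaHCO3, CH2Cl2, rt
Reagents that add atoms: none
Why: Dess–Martin oxidation of the secondary alcohol should give the epoxy methyl ketone under neutral conditions that do not epimerise the epoxide carbon.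

Step 11
Reactants: 14 1-{(2S,3R)-3-[(2R,3E,5E)-2-(TBS-oxy)-3-methylhepta-3,5-dien-1-yl]-3-(propan-2-yl)oxiran-2-yl}ethan-1-one
Product: 15 (2R,3S)-2-[(2R,3E,5E)-2-(TBS-oxy)-3-methylhepta-3,5-dien-1-yl]-2-(propan-2-yl)-3-[1-(triethylsilyloxy)ethenyl]oxirane
Conditions: Et3SiCl, Et3N, LiN(SiMe3)2, THF, −78 °C
Reagents that add atoms: chlorotriethylsilane, CC[Si](Cl)(CC)CC
Why: Kinetic deprotonation at the methyl group (the only enolisable position) with in situ O-silylation should give the 2-silyloxy-1-ene; the epoxide is inert to amide base at −78 °C.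

Step 12
Reactants: 15 (2R,3S)-2-[(2R,3E,5E)-2-(TBS-oxy)-3-methylhepta-3,5-dien-1-yl]-2-(propan-2-yl)-3-[1-(triethylsilyloxy)ethenyl]oxirane
Product: 16 2β-(TBS-oxy)-4β-(TES-oxy)-5αH,8βH-dauc-9-en-6-one (trans-fused)
Conditions: Et3SiOTf (10 mol%), CH2Cl2, −78 °C
Reagents that add atoms: none
Why: Proposed new method: silylation of the oxirane oxygen by Et3SiOTf should weaken the C5–O bond, which is allylic to the enol silyl ether (incipient 2-silyloxyallyl cation); the diene terminus C1 should attack C5 from the side opposite the leaving oxygen while the enol ether carbon C7 closes on C8, and the silyloxocarbenium ion then passes its silyl group on, so that the C4 oxygen ends as the triethylsilyl ether and the catalyst turns over. The closest known reaction type is the silyl-triflate-catalysed intramolecular (4+3) cycloaddition of epoxy enolsilanes carrying tethered furans or unsubstituted dienes; new here are the trisubstituted epoxide and the fully substituted diene terminus that must become a quaternary carbon. The five-membered ring closes by the tether-directed C5–C1 bond (the epoxide carbon C4 inside the new ring, its oxygen outside), and the seven-membered ring closes by (4+3) union of C5–C6–C7 with C8–C9–C10–C1, the second bond C7–C8 being a seven-membered closure of enol ether onto allyl cation. C4 keeps the epoxide configuration (its C–O bond is not broken), C5 is set by inversion at the epoxide carbon, and C1 by the extended transition state in which C2 is the outside substituent of the (E)-diene terminus and the propenyl arm takes the face of the nascent cyclopentane that carries H-2 and H-5, away from the OTBS group and the enol ether, which makes the ring fusion trans; C8 follows from the (E)-propenyl end and is erased in step 13. The step needs C5–O and not C4–O cleavage, attack through the cisoid diene, and closure at C8 and not at C10; allylic stabilisation with nucleophilic assistance at −78 °C, the short tether, and the W-shaped cation with its silyloxy group turned away from the diene are what is relied on.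

Step 13
Reactants: 16 2β-(TBS-oxy)-4β-(TES-oxy)-5αH,8βH-dauc-9-en-6-one
Product: 18 2β-(TBS-oxy)-4β-(TES-oxy)-5αH-dauca-7,9-dien-6-one, via trimethylsilyl enol ether 17 (not isolated)
Conditions: LiN(iPr)2, Me3SiCl, THF, −78 °C; then Pd(OAc)2, MeCN, rt
Reagents that add atoms: none
Why: Saegusa–Ito oxidation: kinetic enolisation should occur at the unhindered C7 methylene (C5 is a neopentyl methine and C4 has no hydrogen), and β-hydride loss from C8 at palladium installs the helper double bond C7=C8 in conjugation with C9=C10.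

Step 14
Reactants: 18 2β-(TBS-oxy)-4β-(TES-oxy)-5αH-dauca-7,9-dien-6-one
Product: 19 2β-(TBS-oxy)-4β-hydroxy-5αH-dauca-7,9-dien-6-one
Conditions: HF·pyridine, pyridine, THF, 0 °C
Reagents that add atoms: none
Why: Selective desilylation: buffered HF·pyridine should cleave the triethylsilyl ether well before the tert-butyldimethylsilyl ether on the neopentyl C2 carbinol, freeing the C4 hydroxyl as a directing group.

Step 15
Reactants: 19 2β-(TBS-oxy)-4β-hydroxy-5αH-dauca-7,9-dien-6-one
Product: 20 2β-(TBS-oxy)-5αH-dauca-7,9-diene-4β,6α-diol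
Conditions: Me4NBH(OAc)3, MeCN/AcOH, −20 °C
Reagents that add atoms: none
Why: Hydroxyl-directed (Evans–Saksena) reduction: the borohydride bound to the C4 oxygen should deliver hydride intramolecularly to the β face of C6, giving the 6α-alcohol anti to the C4 hydroxyl.

Step 16
Reactants: 20 2β-(TBS-oxy)-5αH-dauca-7,9-diene-4β,6α-diol
Product: 21 2β-(TBS-oxy)-5αH-dauc-8-ene-4β,6α-diol
Conditions: H2 (50 bar), Cr(CO)3(η6-naphthalene) (10 mol%), THF, 30 °C
Reagents that add atoms: none
Why: 1,4-Hydrogenation of a cisoid 1,3-diene by an arene–Cr(CO)3 catalyst: the Cr(CO)3 fragment binds the ring-held s-cis diene and adds H2 to its ends C7 and C10, so the double bond must end at C8=C9; no stereocenter is formed.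

Step 17
Reactants: 21 2β-(TBS-oxy)-5αH-dauc-8-ene-4β,6α-diol; 22 4-methoxybenzoyl chloride
Product: 23 2β-(TBS-oxy)-4β-hydroxy-5αH-dauc-8-en-6α-yl 4-methoxybenzoate
Conditions: pyridine, DMAP (cat.), CH2Cl2, 0 °C → rt
Reagents that add atoms: none
Why: Acylation with an aroyl chloride under nucleophilic catalysis should esterify only the secondary C6 hydroxyl; the tertiary C4 hydroxyl does not react under these conditions.

Step 18
Reactants: 23 2β-(TBS-oxy)-4β-hydroxy-5αH-dauc-8-en-6α-yl 4-methoxybenzoate
Product: 24 2β,4β-dihydroxy-5αH-dauc-8-en-6α-yl 4-methoxybenzoate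
Conditions: HF·pyridine, THF, 0 °C → rt
Reagents that add atoms: none
Why: Fluoride cleavage of the silyl ether under mildly acidic conditions, which should avoid ester migration or hydrolysis.

Step 19
Reactants: 24 2β,4β-dihydroxy-5αH-dauc-8-en-6α-yl 4-methoxybenzoate; 25 angelic acid [(Z)-2-methylbut-2-enoic acid]
Product: 27 target, (1R,2R,4R,5S,6S)-4β-hydroxy-2β-[(Z)-2-methylbut-2-enoyloxy]-5αH-dauc-8-en-6α-yl 4-methoxybenzoate, via mixed anhydride 26 (not isolated)
Conditions: 25, 2,4,6-trichlorobenzoyl chloride, Et3N, toluene, rt; then 24, 75 °C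
Reagents that add atoms: none
Why: Yamaguchi esterification: the alcohol should attack the less hindered angeloyl carbonyl of the mixed anhydride; without a nucleophilic catalyst the (Z)-double bond is expected to be kept, and the tertiary C4 hydroxyl stays free.

**Compound list**

1 | (E)-but-2-enal | C/C=C/C=O | starting material
2 | 2-(triphenylphosphoranylidene)propanal | CC(C=O)=P(c1ccccc1)(c1ccccc1)c1ccccc1 | starting material
3 | (2E,4E)-2-methylhexa-2,4-dienal | O=C/C(C)=C/C=C/C | intermediate
4 | allenylboronic acid pinacol ester | C=C=CB1OC(C)(C)C(C)(C)O1 | starting material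
5 | (4R,5E,7E)-5-methylnona-5,7-dien-1-yn-4-ol | C#CC[C@@H](O)/C(C)=C/C=C/C | intermediate
6 | TBS ether of 5 | C#CC[C@@H](O[Si](C)(C)C(C)(C)C)/C(C)=C/C=C/C | intermediate
7 | lithium acetylide of 6 | [Li]C#CC[C@@H](O[Si](C)(C)C(C)(C)C)/C(C)=C/C=C/C | intermediate
8 | methyl (5R,6E,8E)-5-(TBS-oxy)-6-methyldeca-6,8-dien-2-ynoate | COC(=O)C#CC[C@@H](O[Si](C)(C)C(C)(C)C)/C(C)=C/C=C/C | intermediate
9 | methyl (2E,5R,6E,8E)-5-(TBS-oxy)-6-methyl-3-(propan-2-yl)deca-2,6,8-trienoate | COC(=O)/C=C(C(C)C)\C[C@@H](O[Si](C)(C)C(C)(C)C)/C(C)=C/C=C/C | intermediate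
10 | (2E,5R,6E,8E)-5-(TBS-oxy)-6-methyl-3-(propan-2-yl)deca-2,6,8-trien-1-ol | OC/C=C(C(C)C)\C[C@@H](O[Si](C)(C)C(C)(C)C)/C(C)=C/C=C/C | intermediate
11 | (2R,3R)-epoxy alcohol | OC[C@H]1O[C@@]1(C(C)C)C[C@@H](O[Si](C)(C)C(C)(C)C)/C(C)=C/C=C/C | intermediate
12 | (2S,3R)-epoxy aldehyde | O=C[C@H]1O[C@@]1(C(C)C)C[C@@H](O[Si](C)(C)C(C)(C)C)/C(C)=C/C=C/C | intermediate
13 | epoxy secondary alcohol (carbinol epimers) | CC(O)[C@H]1O[C@@]1(C(C)C)C[C@@H](O[Si](C)(C)C(C)(C)C)/C(C)=C/C=C/C | intermediate
14 | (2S,3R)-epoxy methyl ketone | CC(=O)[C@H]1O[C@@]1(C(C)C)C[C@@H](O[Si](C)(C)C(C)(C)C)/C(C)=C/C=C/C | intermediate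
15 | epoxy enolsilane (TES enol ether of 14) | C=C(O[Si](CC)(CC)CC)[C@H]1O[C@@]1(C(C)C)C[C@@H](O[Si](C)(C)C(C)(C)C)/C(C)=C/C=C/C | intermediate
16 | 2β-(TBS-oxy)-4β-(TES-oxy)-5αH,8βH-dauc-9-en-6-one | CC(C)(C)[Si](C)(C)O[C@@H]1C[C@@](O[Si](CC)(CC)CC)(C(C)C)[C@@H]2C(=O)C[C@@H](C)C=C[C@]21C | intermediate
17 | C6 trimethylsilyl enol ether of 16 (dauca-6,9-diene) | CC(C)(C)[Si](C)(C)O[C@@H]1C[C@@](O[Si](CC)(CC)CC)(C(C)C)[C@@H]2C(O[Si](C)(C)C)=C[C@@H](C)C=C[C@]21C | intermediate
18 | 2β-(TBS-oxy)-4β-(TES-oxy)-5αH-dauca-7,9-dien-6-one | CC(C)(C)[Si](C)(C)O[C@@H]1C[C@@](O[Si](CC)(CC)CC)(C(C)C)[C@@H]2C(=O)C=C(C)C=C[C@]21C | intermediate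
19 | 2β-(TBS-oxy)-4β-hydroxy-5αH-dauca-7,9-dien-6-one | CC(C)(C)[Si](C)(C)O[C@@H]1C[C@@](O)(C(C)C)[C@@H]2C(=O)C=C(C)C=C[C@]21C | intermediate
20 | 2β-(TBS-oxy)-5αH-dauca-7,9-diene-4β,6α-diol | CC(C)(C)[Si](C)(C)O[C@@H]1C[C@@](O)(C(C)C)[C@@H]2[C@@H](O)C=C(C)C=C[C@]21C | intermediate
21 | 2β-(TBS-oxy)-5αH-dauc-8-ene-4β,6α-diol | CC(C)(C)[Si](C)(C)O[C@@H]1C[C@@](O)(C(C)C)[C@@H]2[C@@H](O)CC(C)=CC[C@]21C | intermediate
22 | 4-methoxybenzoyl chloride | COc1ccc(cc1)C(=O)Cl | starting material
23 | 2β-(TBS-oxy)-4β-hydroxy-5αH-dauc-8-en-6α-yl 4-methoxybenzoate | CC(C)(C)[Si](C)(C)O[C@@H]1C[C@@](O)(C(C)C)[C@@H]2[C@@H](OC(=O)c3ccc(OC)cc3)CC(C)=CC[C@]21C | intermediate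
24 | 2β,4β-dihydroxy-5αH-dauc-8-en-6α-yl 4-methoxybenzoate | O[C@@H]1C[C@@](O)(C(C)C)[C@@H]2[C@@H](OC(=O)c3ccc(OC)cc3)CC(C)=CC[C@]21C | intermediate
25 | angelic acid | C/C=C(/C)C(=O)O | starting material
26 | angelic 2,4,6-trichlorobenzoic anhydride | C/C=C(/C)C(=O)OC(=O)c1c(Cl)cc(Cl)cc1Cl | intermediate
27 | CNP0204191.1 | C/C=C(/C)C(=O)O[C@@H]1C[C@@](O)(C(C)C)[C@@H]2[C@@H](OC(=O)c3ccc(OC)cc3)CC(C)=CC[C@]21C | target

**Count and risks**

Total steps: 19. Longest linear sequence: 19 steps (1 → 27).

Step 12 (proposed new method). The silylated epoxide may ionise at the tertiary carbon C4 and rearrange by a 1,2-shift instead of opening at C5 with help from the diene. The first C–C bond may also form from a transoid diene, after which the allyl cation cannot close the seven-membered ring and instead loses a proton or closes a five-membered ring at C10. Closure through the compact transition state would give the cis ring fusion. The fallback sets out from epoxy ketone 14 and uses only known reaction types. Samarium diiodide (SmI2, divalent samarium) in THF/MeOH at −90 °C should cleave the Cα–O bond to the β-hydroxy ketone F1. Et3SiOTf with 2,6-lutidine should then give its triethylsilyl ether F2. Kinetic enolisation at the methyl group (LiN(iPr)2, Me3SiCl) should give the trimethylsilyl enol ether F3, and N-chlorosuccinimide the chloromethyl ketone F4. Triethylamine in 2,2,2-trifluoroethanol should then generate the free oxyallyl cation (enolisation toward C5, loss of chloride from C7), whose intramolecular (4+3) cycloaddition with the diene comes back to the route at 16. The leaving group now sits on C7, so the question of which epoxide bond breaks disappears; the price is that C5 is then set by the C4 stereocenter and the tether, no longer by inversion.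

Step 15. Ligand exchange of the hindered tertiary hydroxyl at boron may be too slow, so that hydride arrives intermolecularly on the more open α face and the facial selectivity at C6 is poor or reversed. The fallback sets out from 19 and takes the open face on purpose. Luche reduction (NaBH4, CeCl3·7H2O, MeOH, −78 °C) should give the 6β-alcohol F5. 1,4-Hydrogenation as in step 16 should give the 6β-alcohol with the C8=C9 alkene F6. A Mitsunobu reaction with 4-methoxybenzoic acid (PPh3, DIAD, toluene) should then invert C6 and install the ester in one operation, coming back to the route at 23.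

Step 16. The diene, flanked by the quaternary C1 and the C6 carbinol, may fail to bind the chromium centre, or the catalyst may move the double bond on after the addition. The fallback sets out from 19. Dissolving-metal reduction of the linear dienone (Li, liquid NH3, THF, −78 °C, NH4Cl quench) should add hydrogen at C10 and, by kinetic α-protonation of the dienolate at C7, give the β,γ-unsaturated ketone F7. Hydroxyl-directed reduction as in step 15 then comes back to the route at 21.

**Further compounds**

F1 | step 12 | (4S,6R,7E,9E)-6-(TBS-oxy)-4-hydroxy-7-methyl-4-(propan-2-yl)undeca-7,9-dien-2-one | CC(=O)C[C@](O)(C(C)C)C[C@@H](O[Si](C)(C)C(C)(C)C)/C(C)=C/C=C/C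
F2 | step 12 | triethylsilyl ether of F1 | CC(=O)C[C@](O[Si](CC)(CC)CC)(C(C)C)C[C@@H](O[Si](C)(C)C(C)(C)C)/C(C)=C/C=C/C
F3 | step 12 | 2-(trimethylsilyloxy)-1-ene (kinetic silyl enol ether of F2) | C=C(O[Si](C)(C)C)C[C@](O[Si](CC)(CC)CC)(C(C)C)C[C@@H](O[Si](C)(C)C(C)(C)C)/C(C)=C/C=C/C
F4 | step 12 | (4S,6R,7E,9E)-6-(TBS-oxy)-1-chloro-7-methyl-4-(propan-2-yl)-4-(TES-oxy)undeca-7,9-dien-2-one | ClCC(=O)C[C@](O[Si](CC)(CC)CC)(C(C)C)C[C@@H](O[Si](C)(C)C(C)(C)C)/C(C)=C/C=C/C
F5 | step 15 | 2β-(TBS-oxy)-5αH-dauca-7,9-diene-4β,6β-diol | CC(C)(C)[Si](C)(C)O[C@@H]1C[C@@](O)(C(C)C)[C@@H]2[C@H](O)C=C(C)C=C[C@]21C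
F6 | step 15 | 2β-(TBS-oxy)-5αH-dauc-8-ene-4β,6β-diol | CC(C)(C)[Si](C)(C)O[C@@H]1C[C@@](O)(C(C)C)[C@@H]2[C@H](O)CC(C)=CC[C@]21C
F7 | step 16 | 2β-(TBS-oxy)-4β-hydroxy-5αH-dauc-8-en-6-one | CC(C)(C)[Si](C)(C)O[C@@H]1C[C@@](O)(C(C)C)[C@@H]2C(=O)CC(C)=CC[C@]21C
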